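**Plan**

- Locants: the ring carbons are C1–C14. C1 is the isopropyl-bearing alkene carbon, C2 the alkene CH, C3/C4 the oxirane CH and C–CH3, C8 the CH–CH2OH carbon (C19 = CH2OH), C9 a ketone, C12 the CH–CH3, C13 the CHOH and C14 the enone carbonyl.
- Enabling feature: C12 (methyl) and C13 (hydroxyl) lie between the C14 ketone and the C9 ketone three carbons away. Once C10–C11 is read as a reduced enone, C13 is the aldehyde of a C13–C14 2-oxoaldehyde and C12 the γ-carbon of a C9 dienolate.
- Cuts: C10–C11 (back to an enone), ring bond C12–C13 (vinylogous aldol), C1=C2 (Horner–Wadsworth–Emmons), C8–C9 (aldol with pent-2-enal), C7–C8 (cross-metathesis); the oxirane goes back to nerol.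
- Forward order: oxirane first (step 1); the chain then grows C7 → C8/C19 → C9–C12, then C1/C13/C14 are attached at C2; the 14-membered carbocycle closes at C12–C13 in step 19.
- Stereochemistry: C3/C4 from Sharpless epoxidation, C8 from an Evans syn-aldol, the C1=C2 E geometry from the olefination, C12/C13 from the chiral copper complex during ring closure.

Key step: step 19

Remark: the target is taken as (3S,4R,8S,12R,13S) with C1=C2 E (plan locants), as read from the SMILES.
Remark: (S,S)-tBu-box is 2,2′-(propane-2,2-diyl)bis[(4S)-4-tert-butyl-4,5-dihydro-1,3-oxazole]; its divalent copper complex is assumed to leave the Si face of the chelated C13 aldehyde open, as with glyoxylate esters. If the other face reacts, the (R,R) ligand is used with no other change.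

**Route**

Step 1
Reactants: 1 nerol
Product: 2 [(2S,3R)-3-methyl-3-(4-methylpent-3-en-1-yl)oxiran-2-yl]methanol
Conditions: Ti(OiPr)4 (cat), L-(+)-diethyl tartrate (cat), tBuOOH, 4 Å molecular sieves, CH2Cl2, −20 °C
Reagents that add atoms: tert-butyl hydroperoxide, CC(C)(C)OO
Why: Sharpless asymmetric epoxidation acts only on the allylic alkene, and L-(+)-tartrate delivers oxygen to the face that gives the 2S,3R oxirane (C3 S and C4 R of the target), the same sense that converts geraniol into its 2S,3S epoxide.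

Step 2
Reactants: 2 [(2S,3R)-3-methyl-3-(4-methylpent-3-en-1-yl)oxiran-2-yl]methanol
Product: 3 [(2S,3R)-3-methyl-3-(4-methylpent-3-en-1-yl)oxiran-2-yl]methyl pivalate
Conditions: PivCl, Et3N, DMAP (cat), CH2Cl2, 0 °C
Reagents that add atoms: pivaloyl chloride, CC(C)(C)C(Cl)=O
Why: Acylation of the primary alcohol; the pivalate has no enolisable hydrogen, should resist LiBH4 at 0 °C and can later be removed reductively without acid or fluoride.

Step 3
Reactants: 4 (4R)-4-benzyl-1,3-oxazolidin-2-one; 5 prop-2-enoyl chloride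
Product: 7 (4R)-4-benzyl-3-(prop-2-enoyl)-1,3-oxazolidin-2-one, via lithium oxazolidinide 6 (not isolated)
Conditions: nBuLi, THF, −78 °C; then 5, −78 → 0 °C
Reagents that add atoms: none
Why: N-Acylation of the lithiated oxazolidinone by the acid chloride at low temperature, the standard entry to N-enoyl imides; the stereocentre of 4 is not involved.

Step 4
Reactants: 3 [(2S,3R)-3-methyl-3-(4-methylpent-3-en-1-yl)oxiran-2-yl]methyl pivalate; 7 (4R)-4-benzyl-3-(prop-2-enoyl)-1,3-oxazolidin-2-one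
Product: 8 [(2S,3R)-3-{(3E)-5-[(4R)-4-benzyl-2-oxo-1,3-oxazolidin-3-yl]-5-oxopent-3-en-1-yl}-3-methyloxiran-2-yl]methyl pivalate
Conditions: second-generation Hoveyda–Grubbs catalyst (5 mol %), 7 (2 equiv), CH2Cl2, 40 °C
Reagents that add atoms: none
Why: Olefin cross-metathesis: the isopropylidene terminus of 3 (its only alkene) exchanges with the electron-poor acrylimide, isobutene escapes and the E-enimide is expected, which joins C7 to C8 and C19.

Step 5
Reactants: 8 [(2S,3R)-3-{(3E)-5-[(4R)-4-benzyl-2-oxo-1,3-oxazolidin-3-yl]-5-oxopent-3-en-1-yl}-3-methyloxiran-2-yl]methyl pivalate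
Product: 9 [(2S,3R)-3-{5-[(4R)-4-benzyl-2-oxo-1,3-oxazolidin-3-yl]-5-oxopentyl}-3-methyloxiran-2-yl]methyl pivalate
Conditions: H2 (1 atm), Pd/C (palladium on carbon), EtOAc, rt
Reagents that add atoms: none
Why: Heterogeneous catalytic hydrogenation saturates the conjugated C7=C8 bond, while the trisubstituted oxirane, the pivalate and the C-bound benzyl group of the auxiliary are inert under neutral conditions.

Step 6
Reactants: 9 [(2S,3R)-3-{5-[(4R)-4-benzyl-2-oxo-1,3-oxazolidin-3-yl]-5-oxopentyl}-3-methyloxiran-2-yl]methyl pivalate; 10 (2E)-pent-2-enal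
Product: 13 [(2S,3R)-3-{(4R,5S,6E)-4-[(4R)-4-benzyl-2-oxo-1,3-oxazolidine-3-carbonyl]-5-hydroxynon-6-en-1-yl}-3-methyloxiran-2-yl]methyl pivalate, via dibutylboron Z-enolate 11 (not isolated), via dibutylboron aldolate 12 (not isolated)
Conditions: Bu2BOTf, iPr2NEt, CH2Cl2, −78 → 0 °C; then 10, −78 → 0 °C; then H2O2, MeOH, pH 7 buffer, 0 °C
Reagents that add atoms: none
Why: Evans syn-aldol reaction: the Z-boron enolate reacts through a chair Zimmerman–Traxler transition state on the face away from the benzyl group of the (R)-auxiliary, which sets C8 (R in 13, the centre that is 8S in the target once C19 is reduced and C9 oxidised) and the C9 carbinol (S, oxidised later), and the enal reacts only at its carbonyl.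

Step 7
Reactants: 13 [(2S,3R)-3-{(4R,5S,6E)-4-[(4R)-4-benzyl-2-oxo-1,3-oxazolidine-3-carbonyl]-5-hydroxynon-6-en-1-yl}-3-methyloxiran-2-yl]methyl pivalate
Product: 14 [(2S,3R)-3-[(4S,5S,6E)-5-hydroxy-4-(hydroxymethyl)non-6-en-1-yl]-3-methyloxiran-2-yl]methyl pivalate
Conditions: LiBH4, H2O (1 equiv), Et2O, 0 °C
Reagents that add atoms: none
Why: Reductive cleavage of the imide with LiBH4 releases the C19 primary alcohol and the auxiliary without epimerising C8, the activated exocyclic imide carbonyl being reduced much faster than the hindered pivalate or the oxirane.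

Step 8
Reactants: 14 [(2S,3R)-3-[(4S,5S,6E)-5-hydroxy-4-(hydroxymethyl)non-6-en-1-yl]-3-methyloxiran-2-yl]methyl pivalate
Product: 15 [(2S,3R)-3-[(4S,5S,6E)-4-{[(tert-butyldimethylsilyl)oxy]methyl}-5-hydroxynon-6-en-1-yl]-3-methyloxiran-2-yl]methyl pivalate
Conditions: TBSCl (1.05 equiv), imidazole, CH2Cl2, 0 °C
Reagents that add atoms: tert-butyldimethylsilyl chloride, CC(C)(C)[Si](C)(C)Cl
Why: Silylation with one equivalent of the chloride selects the primary C19 hydroxyl over the secondary allylic C9 hydroxyl on steric grounds.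

Step 9
Reactants: 15 [(2S,3R)-3-[(4S,5S,6E)-4-{[(tert-butyldimethylsilyl)oxy]methyl}-5-hydroxynon-6-en-1-yl]-3-methyloxiran-2-yl]methyl pivalate
Product: 16 [(2S,3R)-3-[(4S,6E)-4-{[(tert-butyldimethylsilyl)oxy]methyl}-5-oxonon-6-en-1-yl]-3-methyloxiran-2-yl]methyl pivalate
Conditions: Dess–Martin periodinane, NaHCO3, CH2Cl2, 0 °C → rt
Reagents that add atoms: none
Why: Dess–Martin oxidation of the allylic alcohol gives the E-enone under buffered, non-basic conditions, so the α-stereocentre C8 and its β-silyloxy group are not disturbed.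

Step 10
Reactants: 16 [(2S,3R)-3-[(4S,6E)-4-{[(tert-butyldimethylsilyl)oxy]methyl}-5-oxonon-6-en-1-yl]-3-methyloxiran-2-yl]methyl pivalate
Product: 17 [(2S,3R)-3-[(4S,5Z,7E)-4-{[(tert-butyldimethylsilyl)oxy]methyl}-5-[(triisopropylsilyl)oxy]nona-5,7-dien-1-yl]-3-methyloxiran-2-yl]methyl pivalate
Conditions: TIPSOTf, Et3N, CH2Cl2, −78 → 0 °C
Reagents that add atoms: triisopropylsilyl trifluoromethanesulfonate, CC(C)[Si](OS(=O)(=O)C(F)(F)F)(C(C)C)C(C)C
Why: Soft enolisation (silyl triflate and amine) should silylate the enone oxygen and remove a γ-proton at C12 rather than the tertiary C8–H, because the cross-conjugated alternative is a tetrasubstituted enol ether crowded by the triisopropylsilyl group, and the s-cis enone should give the 9Z,11E dienol ether (plan locants) with C8 untouched.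

Step 11
Reactants: 18 isobutylmagnesium bromide; 19 diethyl chlorophosphate
Product: 20 diethyl (2-methylpropyl)phosphonate
Conditions: THF, −78 → 0 °C (18 added to 19)
Reagents that add atoms: none
Why: Nucleophilic substitution at phosphorus: the Grignard reagent displaces chloride from the chlorophosphate, and inverse addition at low temperature stops the reaction at the phosphonate.

Step 12
Reactants: 21 methyl glycolate
Product: 22 methyl 2-[(tert-butyldimethylsilyl)oxy]acetate
Conditions: TBSCl, imidazole, DMF, rt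
Reagents that add atoms: tert-butyldimethylsilyl chloride, CC(C)(C)[Si](C)(C)Cl
Why: Standard silyl protection of the hydroxyl so that the ester can be attacked by a carbanion in the next step.

Step 13
Reactants: 20 diethyl (2-methylpropyl)phosphonate; 22 methyl 2-[(tert-butyldimethylsilyl)oxy]acetate
Product: 24 diethyl {1-[(tert-butyldimethylsilyl)oxy]-4-methyl-2-oxopentan-3-yl}phosphonate (racemic), via lithiated phosphonate 23 (not isolated)
Conditions: 20 (2 equiv), nBuLi (2 equiv), THF, −78 °C; then 22 (1 equiv), −78 → 0 °C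
Reagents that add atoms: none
Why: Claisen-type acylation of the α-lithiated phosphonate by the ester gives the β-ketophosphonate, whose acidic C–H consumes the second equivalent of carbanion and so prevents over-addition; the new stereocentre is racemic and is destroyed in step 17.

Step 14
Reactants: 24 diethyl {1-[(tert-butyldimethylsilyl)oxy]-4-methyl-2-oxopentan-3-yl}phosphonate
Product: 25 diethyl (1-hydroxy-4-methyl-2-oxopentan-3-yl)phosphonate (racemic)
Conditions: aq HF, MeCN, 0 °C → rt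
Reagents that add atoms: none
Why: Fluoride desilylation frees the primary α-ketol at this stage, so that no protecting group has to be removed later in the presence of the silyl dienol ether.

Step 15
Reactants: 17 [(2S,3R)-3-[(4S,5Z,7E)-4-{[(tert-butyldimethylsilyl)oxy]methyl}-5-[(triisopropylsilyl)oxy]nona-5,7-dien-1-yl]-3-methyloxiran-2-yl]methyl pivalate
Product: 26 [(2S,3R)-3-[(4S,5Z,7E)-4-{[(tert-butyldimethylsilyl)oxy]methyl}-5-[(triisopropylsilyl)oxy]nona-5,7-dien-1-yl]-3-methyloxiran-2-yl]methanol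
Conditions: iBu2AlH, CH2Cl2, −78 °C
Reagents that add atoms: none
Why: Reductive cleavage of the pivalate ester by iBu2AlH at −78 °C should leave the silyl dienol ether, the silyl ether and the oxirane untouched, which acid, fluoride or oxidative deprotections would not.

Step 16
Reactants: 26 [(2S,3R)-3-[(4S,5Z,7E)-4-{[(tert-butyldimethylsilyl)oxy]methyl}-5-[(triisopropylsilyl)oxy]nona-5,7-dien-1-yl]-3-methyloxiran-2-yl]methanol
Product: 27 (2R,3R)-3-[(4S,5Z,7E)-4-{[(tert-butyldimethylsilyl)oxy]methyl}-5-[(triisopropylsilyl)oxy]nona-5,7-dien-1-yl]-3-methyloxirane-2-carbaldehyde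
Conditions: Dess–Martin periodinane, NaHCO3, CH2Cl2, 0 °C
Reagents that add atoms: none
Why: Buffered Dess–Martin oxidation gives the α,β-epoxy aldehyde without acid that could open the oxirane or hydrolyse the dienol ether, and C3 cannot epimerise because enolisation would put a double bond into the oxirane (the descriptor changes to R only through CIP priority).

Step 17
Reactants: 27 (2R,3R)-3-[(4S,5Z,7E)-4-{[(tert-butyldimethylsilyl)oxy]methyl}-5-[(triisopropylsilyl)oxy]nona-5,7-dien-1-yl]-3-methyloxirane-2-carbaldehyde; 25 diethyl (1-hydroxy-4-methyl-2-oxopentan-3-yl)phosphonate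
Product: 28 (3E)-4-{(2S,3R)-3-[(4S,5Z,7E)-4-{[(tert-butyldimethylsilyl)oxy]methyl}-5-[(triisopropylsilyl)oxy]nona-5,7-dien-1-yl]-3-methyloxiran-2-yl}-1-hydroxy-3-(propan-2-yl)but-3-en-2-one
Conditions: Ba(OH)2, THF/H2O (40:1), 0 °C → rt
Reagents that add atoms: none
Why: Horner–Wadsworth–Emmons olefination: the carbanion of 25 adds to the unhindered, activated epoxy aldehyde and the elimination should place the oxiranyl group trans to the acyl group (E, the geometry favoured for 2-alkyl enones), although the α-branched phosphonate will react slowly; the mild base tolerates the free hydroxyl and the dienol ether.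

Step 18
Reactants: 28 (3E)-4-{(2S,3R)-3-[(4S,5Z,7E)-4-{[(tert-butyldimethylsilyl)oxy]methyl}-5-[(triisopropylsilyl)oxy]nona-5,7-dien-1-yl]-3-methyloxiran-2-yl}-1-hydroxy-3-(propan-2-yl)but-3-en-2-one
Product: 29 (3E)-4-{(2S,3R)-3-[(4S,5Z,7E)-4-{[(tert-butyldimethylsilyl)oxy]methyl}-5-[(triisopropylsilyl)oxy]nona-5,7-dien-1-yl]-3-methyloxiran-2-yl}-2-oxo-3-(propan-2-yl)but-3-enal
Conditions: Dess–Martin periodinane, NaHCO3, CH2Cl2, 0 °C → rt; filtered under argon without aqueous work-up and used at once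
Reagents that add atoms: none
Why: Dess–Martin oxidation of the primary α-ketol gives the 2-oxoaldehyde, and buffering plus a non-aqueous work-up should preserve the dienol ether and avoid the aldehyde hydrate.

Step 19
Reactants: 29 (3E)-4-{(2S,3R)-3-[(4S,5Z,7E)-4-{[(tert-butyldimethylsilyl)oxy]methyl}-5-[(triisopropylsilyl)oxy]nona-5,7-dien-1-yl]-3-methyloxiran-2-yl}-2-oxo-3-(propan-2-yl)but-3-enal
Product: 30 (1S,2E,5S,6R,7E,10S,14R)-10-{[(tert-butyldimethylsilyl)oxy]methyl}-6,14-dimethyl-3-(propan-2-yl)-5-[(triisopropylsilyl)oxy]-15-oxabicyclo[12.1.0]pentadeca-2,7-diene-4,9-dione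
Conditions: [Cu((S,S)-tBu-box)](SbF6)2 (20 mol %), CH2Cl2, −78 → −40 °C, 29 added by syringe pump over 12 h (final 1 mM)
Reagents that add atoms: none
Why: Proposed new method: the C13–C14 dicarbonyl of 29 should bind the divalent copper centre through both oxygens in a square-planar five-membered chelate that activates the aldehyde, the silyl dienol ether adds to it through its γ-carbon C12 in an open transition state, and transfer of the triisopropylsilyl group from O9 to O13 releases the C9 enone and the catalyst. The closest known reaction type is the copper bis(oxazoline)-catalysed Mukaiyama and vinylogous Mukaiyama aldol addition to chelating glyoxylates, pyruvates and (benzyloxy)acetaldehyde, which is established between molecules but not as a macrocyclisation. The 14-membered carbocycle closes by a 14-exo-trig attack of C12 on the C13 carbonyl, which slow addition into dilute catalyst solution and the rigid C1=C2 alkene, oxirane and planar dienol ether of the chain should favour over intermolecular addition. C13 (S) is set by the ligand, whose tert-butyl group should shield the Re face of the chelated aldehyde as in glyoxylate additions, and C12 (R) by the 12,13-syn preference of an antiperiplanar open transition state of the 11E dienol ether, the less secure of the two. The step needs γ- over α-attack (favoured by the bulky silyl group on O9), aldehyde over ketone and over conjugate addition at C2 (the aldehyde is the most electrophilic site and C2 is flanked by the isopropyl group and the oxirane) and an intact oxirane (the chelated complex is only a mild Lewis acid).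

Step 20
Reactants: 30 (1S,2E,5S,6R,7E,10S,14R)-10-{[(tert-butyldimethylsilyl)oxy]methyl}-6,14-dimethyl-3-(propan-2-yl)-5-[(triisopropylsilyl)oxy]-15-oxabicyclo[12.1.0]pentadeca-2,7-diene-4,9-dione
Product: 31 (1S,2E,5S,6R,10S,14R)-10-{[(tert-butyldimethylsilyl)oxy]methyl}-6,14-dimethyl-3-(propan-2-yl)-5-[(triisopropylsilyl)oxy]-15-oxabicyclo[12.1.0]pentadec-2-ene-4,9-dione
Conditions: [(Ph3P)CuH]6 (0.4 equiv), H2O (5 equiv), degassed toluene, 0 °C → rt
Reagents that add atoms: none
Why: Conjugate reduction by copper hydride: the phosphine copper hydride hexamer should deliver hydride to C11 of the disubstituted C10=C11 enone much faster than to C2 of the α-branched, oxirane-flanked C1=C2 enone, and water protonates the copper enolate before it can add across the ring; no stereocentre is formed.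

Step 21
Reactants: 31 (1S,2E,5S,6R,10S,14R)-10-{[(tert-butyldimethylsilyl)oxy]methyl}-6,14-dimethyl-3-(propan-2-yl)-5-[(triisopropylsilyl)oxy]-15-oxabicyclo[12.1.0]pentadec-2-ene-4,9-dione
Product: 32 (1S,2E,5S,6R,10S,14R)-5-hydroxy-10-(hydroxymethyl)-6,14-dimethyl-3-(propan-2-yl)-15-oxabicyclo[12.1.0]pentadec-2-ene-4,9-dione (CNP0110598.2)
Conditions: HF·pyridine, pyridine, THF, 0 °C → rt
Reagents that add atoms: none
Why: Fluoride desilylation with pyridine-buffered HF·pyridine should remove the primary tert-butyldimethylsilyl ether and the α-keto triisopropylsilyl ether under conditions mild enough for the trisubstituted oxirane and the β-hydroxy ketone.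

**Compound list**

1 | nerol, (2Z)-3,7-dimethylocta-2,6-dien-1-ol | CC(C)=CCC/C(C)=C\CO | starting material
2 | [(2S,3R)-3-methyl-3-(4-methylpent-3-en-1-yl)oxiran-2-yl]methanol | OC[C@@H]1O[C@]1(C)CCC=C(C)C | intermediate
3 | [(2S,3R)-3-methyl-3-(4-methylpent-3-en-1-yl)oxiran-2-yl]methyl pivalate | CC(C)(C)C(=O)OC[C@@H]1O[C@]1(C)CCC=C(C)C | intermediate
4 | (4R)-4-benzyl-1,3-oxazolidin-2-one | O=C1N[C@H](Cc2ccccc2)CO1 | starting material
5 | prop-2-enoyl chloride (acryloyl chloride) | C=CC(Cl)=O | starting material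
6 | lithium salt of 4 (formed in the flask, not isolated) | [Li]N1[C@H](Cc2ccccc2)COC1=O | intermediate
7 | (4R)-4-benzyl-3-(prop-2-enoyl)-1,3-oxazolidin-2-one | C=CC(=O)N1[C@H](Cc2ccccc2)COC1=O | intermediate
8 | [(2S,3R)-3-{(3E)-5-[(4R)-4-benzyl-2-oxo-1,3-oxazolidin-3-yl]-5-oxopent-3-en-1-yl}-3-methyloxiran-2-yl]methyl pivalate | CC(C)(C)C(=O)OC[C@@H]1O[C@]1(C)CC/C=C/C(=O)N1[C@H](Cc2ccccc2)COC1=O | intermediate
9 | [(2S,3R)-3-{5-[(4R)-4-benzyl-2-oxo-1,3-oxazolidin-3-yl]-5-oxopentyl}-3-methyloxiran-2-yl]methyl pivalate | CC(C)(C)C(=O)OC[C@@H]1O[C@]1(C)CCCCC(=O)N1[C@H](Cc2ccccc2)COC1=O | intermediate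
10 | (2E)-pent-2-enal | CC/C=C/C=O | starting material
11 | dibutylboron Z-enolate of 9 (not isolated) | CCCCB(CCCC)O/C(=C\CCC[C@@]1(C)O[C@H]1COC(=O)C(C)(C)C)N1[C@H](Cc2ccccc2)COC1=O | intermediate
12 | dibutylboron aldolate of 13 (not isolated) | CC(C)(C)C(=O)OC[C@@H]1O[C@]1(C)CCC[C@H]([C@@H](OB(CCCC)CCCC)/C=C/CC)C(=O)N1[C@H](Cc2ccccc2)COC1=O | intermediate
13 | [(2S,3R)-3-{(4R,5S,6E)-4-[(4R)-4-benzyl-2-oxo-1,3-oxazolidine-3-carbonyl]-5-hydroxynon-6-en-1-yl}-3-methyloxiran-2-yl]methyl pivalate | CC(C)(C)C(=O)OC[C@@H]1O[C@]1(C)CCC[C@H]([C@@H](O)/C=C/CC)C(=O)N1[C@H](Cc2ccccc2)COC1=O | intermediate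
14 | [(2S,3R)-3-[(4S,5S,6E)-5-hydroxy-4-(hydroxymethyl)non-6-en-1-yl]-3-methyloxiran-2-yl]methyl pivalate | CC(C)(C)C(=O)OC[C@@H]1O[C@]1(C)CCC[C@H]([C@@H](O)/C=C/CC)CO | intermediate
15 | [(2S,3R)-3-[(4S,5S,6E)-4-{[(tert-butyldimethylsilyl)oxy]methyl}-5-hydroxynon-6-en-1-yl]-3-methyloxiran-2-yl]methyl pivalate | CC(C)(C)C(=O)OC[C@@H]1O[C@]1(C)CCC[C@H]([C@@H](O)/C=C/CC)CO[Si](C)(C)C(C)(C)C | intermediate
16 | [(2S,3R)-3-[(4S,6E)-4-{[(tert-butyldimethylsilyl)oxy]methyl}-5-oxonon-6-en-1-yl]-3-methyloxiran-2-yl]methyl pivalate | CC(C)(C)C(=O)OC[C@@H]1O[C@]1(C)CCC[C@@H](CO[Si](C)(C)C(C)(C)C)C(=O)/C=C/CC | intermediate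
17 | [(2S,3R)-3-[(4S,5Z,7E)-4-{[(tert-butyldimethylsilyl)oxy]methyl}-5-[(triisopropylsilyl)oxy]nona-5,7-dien-1-yl]-3-methyloxiran-2-yl]methyl pivalate | CC(C)(C)C(=O)OC[C@@H]1O[C@]1(C)CCC[C@@H](CO[Si](C)(C)C(C)(C)C)/C(O[Si](C(C)C)(C(C)C)C(C)C)=C/C=C/C | intermediate
18 | isobutylmagnesium bromide | CC(C)C[Mg]Br | starting material
19 | diethyl chlorophosphate | CCOP(=O)(Cl)OCC | starting material
20 | diethyl (2-methylpropyl)phosphonate | CCOP(=O)(CC(C)C)OCC | intermediate
21 | methyl glycolate | COC(=O)CO | starting material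
22 | methyl 2-[(tert-butyldimethylsilyl)oxy]acetate | COC(=O)CO[Si](C)(C)C(C)(C)C | intermediate
23 | diethyl (1-lithio-2-methylpropyl)phosphonate (not isolated) | [Li]C(C(C)C)P(=O)(OCC)OCC | intermediate
24 | diethyl {1-[(tert-butyldimethylsilyl)oxy]-4-methyl-2-oxopentan-3-yl}phosphonate (racemic) | CCOP(=O)(OCC)C(C(C)C)C(=O)CO[Si](C)(C)C(C)(C)C | intermediate
25 | diethyl (1-hydroxy-4-methyl-2-oxopentan-3-yl)phosphonate (racemic) | CCOP(=O)(OCC)C(C(C)C)C(=O)CO | intermediate
26 | [(2S,3R)-3-[(4S,5Z,7E)-4-{[(tert-butyldimethylsilyl)oxy]methyl}-5-[(triisopropylsilyl)oxy]nona-5,7-dien-1-yl]-3-methyloxiran-2-yl]methanol | OC[C@@H]1O[C@]1(C)CCC[C@@H](CO[Si](C)(C)C(C)(C)C)/C(O[Si](C(C)C)(C(C)C)C(C)C)=C/C=C/C | intermediate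
27 | (2R,3R)-3-[(4S,5Z,7E)-4-{[(tert-butyldimethylsilyl)oxy]methyl}-5-[(triisopropylsilyl)oxy]nona-5,7-dien-1-yl]-3-methyloxirane-2-carbaldehyde | O=C[C@@H]1O[C@]1(C)CCC[C@@H](CO[Si](C)(C)C(C)(C)C)/C(O[Si](C(C)C)(C(C)C)C(C)C)=C/C=C/C | intermediate
28 | (3E)-4-{(2S,3R)-3-[(4S,5Z,7E)-4-{[(tert-butyldimethylsilyl)oxy]methyl}-5-[(triisopropylsilyl)oxy]nona-5,7-dien-1-yl]-3-methyloxiran-2-yl}-1-hydroxy-3-(propan-2-yl)but-3-en-2-one | OCC(=O)/C(C(C)C)=C/[C@@H]1O[C@]1(C)CCC[C@@H](CO[Si](C)(C)C(C)(C)C)/C(O[Si](C(C)C)(C(C)C)C(C)C)=C/C=C/C | intermediate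
29 | (3E)-4-{(2S,3R)-3-[(4S,5Z,7E)-4-{[(tert-butyldimethylsilyl)oxy]methyl}-5-[(triisopropylsilyl)oxy]nona-5,7-dien-1-yl]-3-methyloxiran-2-yl}-2-oxo-3-(propan-2-yl)but-3-enal (precursor of the key step) | O=CC(=O)/C(C(C)C)=C/[C@@H]1O[C@]1(C)CCC[C@@H](CO[Si](C)(C)C(C)(C)C)/C(O[Si](C(C)C)(C(C)C)C(C)C)=C/C=C/C | intermediate
30 | (1S,2E,5S,6R,7E,10S,14R)-10-{[(tert-butyldimethylsilyl)oxy]methyl}-6,14-dimethyl-3-(propan-2-yl)-5-[(triisopropylsilyl)oxy]-15-oxabicyclo[12.1.0]pentadeca-2,7-diene-4,9-dione (product of the key step; plan locants 3S,4R,8S,12R,13S) | CC(C)/C1=C\[C@@H]2O[C@]2(C)CCC[C@@H](CO[Si](C)(C)C(C)(C)C)C(=O)/C=C/[C@@H](C)[C@H](O[Si](C(C)C)(C(C)C)C(C)C)C1=O | intermediate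
31 | (1S,2E,5S,6R,10S,14R)-10-{[(tert-butyldimethylsilyl)oxy]methyl}-6,14-dimethyl-3-(propan-2-yl)-5-[(triisopropylsilyl)oxy]-15-oxabicyclo[12.1.0]pentadec-2-ene-4,9-dione | CC(C)/C1=C\[C@@H]2O[C@]2(C)CCC[C@@H](CO[Si](C)(C)C(C)(C)C)C(=O)CC[C@@H](C)[C@H](O[Si](C(C)C)(C(C)C)C(C)C)C1=O | intermediate
32 | (1S,2E,5S,6R,10S,14R)-5-hydroxy-10-(hydroxymethyl)-6,14-dimethyl-3-(propan-2-yl)-15-oxabicyclo[12.1.0]pentadec-2-ene-4,9-dione, CNP0110598.2 | CC(C)/C1=C\[C@@H]2O[C@]2(C)CCC[C@@H](CO)C(=O)CC[C@@H](C)[C@H](O)C1=O | target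

**Step count and risks**

Total step count: 21. Longest linear sequence: 16 steps from nerol (steps 1, 2, 4–10, 15–21).

Steps most likely to fail:

1. Step 19 (Proposed new method). Intermolecular aldol addition may outrun ring closure, the dienol ether may attack through C10, slow silyl transfer may stall the copper complex, or the facial or syn/anti sense may be wrong. The fallback forms C12–C13 between molecules and closes the ring at C10=C11 by metathesis, all with known reactions. It sets out from 15. iBu2AlH at −78 °C removes the pivalate to give [(2S,3R)-3-[(4S,5S,6E)-4-{[(tert-butyldimethylsilyl)oxy]methyl}-5-hydroxynon-6-en-1-yl]-3-methyloxiran-2-yl]methanol F1. Dess–Martin periodinane oxidises both hydroxyls to the epoxy aldehyde enone F2. Horner–Wadsworth–Emmons reaction with 25 (Ba(OH)2) gives the hydroxy dienedione F3, and a second Dess–Martin oxidation gives the 2-oxoaldehyde F4. Roush asymmetric crotylboration with the (Z)-crotylboronate of (R,R)-diisopropyl tartrate (toluene, −78 °C, 4 Å molecular sieves) should attack the Si face of C13 and, through the Z geometry, give the 12R,13S syn homoallylic alcohol F5. Second-generation Grubbs catalyst in dilute CH2Cl2 at 40 °C then closes the 14-membered ring between the vinyl group and the C9 pentenone, with loss of but-1-ene, to the macrocyclic hydroxy enone F6. TIPSOTf and 2,6-lutidine bring the route back at 30.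

2. Step 10. Deprotonation may occur at C8 instead of C12, which would erase the C8 configuration and give a cross-conjugated diene. The fallback enolises while C19 is still the imide carbonyl. It sets out from 13. Dess–Martin oxidation gives the β-keto imide F7, in which allylic 1,3-strain holds the C8–H in the imide plane, a known reason why such imides are not deprotonated there by amines. TIPSOTf and Et3N can then enolise only towards C12 and give the imide dienol ether F8. LiBH4 cleaves the auxiliary to the primary alcohol F9, and TBSCl with imidazole brings the route back at 17.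

3. Step 20. Hydride may also add to C2 of the second enone, or the copper enolate at C10 may add across the ring to the C14 ketone. The fallback replaces hydride conjugate addition by concerted hydrogen transfer from diimide (2-nitrobenzenesulfonohydrazide, Et3N, CH2Cl2, rt). Diimide reduces the trans-disubstituted C10=C11 bond far faster than the trisubstituted C1=C2 bond and forms no enolate. It sets out from 30 and comes back at 31; no new compound arises (F0).

**Further compounds**

F1 | step 19 | [(2S,3R)-3-[(4S,5S,6E)-4-{[(tert-butyldimethylsilyl)oxy]methyl}-5-hydroxynon-6-en-1-yl]-3-methyloxiran-2-yl]methanol | OC[C@@H]1O[C@]1(C)CCC[C@H]([C@@H](O)/C=C/CC)CO[Si](C)(C)C(C)(C)C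
F2 | step 19 | (2R,3R)-3-[(4S,6E)-4-{[(tert-butyldimethylsilyl)oxy]methyl}-5-oxonon-6-en-1-yl]-3-methyloxirane-2-carbaldehyde | O=C[C@@H]1O[C@]1(C)CCC[C@@H](CO[Si](C)(C)C(C)(C)C)C(=O)/C=C/CC
F3 | step 19 | (3E)-4-{(2S,3R)-3-[(4S,6E)-4-{[(tert-butyldimethylsilyl)oxy]methyl}-5-oxonon-6-en-1-yl]-3-methyloxiran-2-yl}-1-hydroxy-3-(propan-2-yl)but-3-en-2-one | OCC(=O)/C(C(C)C)=C/[C@@H]1O[C@]1(C)CCC[C@@H](CO[Si](C)(C)C(C)(C)C)C(=O)/C=C/CC
F4 | step 19 | (3E)-4-{(2S,3R)-3-[(4S,6E)-4-{[(tert-butyldimethylsilyl)oxy]methyl}-5-oxonon-6-en-1-yl]-3-methyloxiran-2-yl}-2-oxo-3-(propan-2-yl)but-3-enal | O=CC(=O)/C(C(C)C)=C/[C@@H]1O[C@]1(C)CCC[C@@H](CO[Si](C)(C)C(C)(C)C)C(=O)/C=C/CC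
F5 | step 19 | (1E,4S,5R)-1-{(2S,3R)-3-[(4S,6E)-4-{[(tert-butyldimethylsilyl)oxy]methyl}-5-oxonon-6-en-1-yl]-3-methyloxiran-2-yl}-4-hydroxy-5-methyl-2-(propan-2-yl)hepta-1,6-dien-3-one | C=C[C@@H](C)[C@H](O)C(=O)/C(C(C)C)=C/[C@@H]1O[C@]1(C)CCC[C@@H](CO[Si](C)(C)C(C)(C)C)C(=O)/C=C/CC
F6 | step 19 | (1S,2E,5S,6R,7E,10S,14R)-10-{[(tert-butyldimethylsilyl)oxy]methyl}-5-hydroxy-6,14-dimethyl-3-(propan-2-yl)-15-oxabicyclo[12.1.0]pentadeca-2,7-diene-4,9-dione | CC(C)/C1=C\[C@@H]2O[C@]2(C)CCC[C@@H](CO[Si](C)(C)C(C)(C)C)C(=O)/C=C/[C@@H](C)[C@H](O)C1=O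
F7 | step 10 | [(2S,3R)-3-{(4R,6E)-4-[(4R)-4-benzyl-2-oxo-1,3-oxazolidine-3-carbonyl]-5-oxonon-6-en-1-yl}-3-methyloxiran-2-yl]methyl pivalate | CC(C)(C)C(=O)OC[C@@H]1O[C@]1(C)CCC[C@H](C(=O)/C=C/CC)C(=O)N1[C@H](Cc2ccccc2)COC1=O
F8 | step 10 | [(2S,3R)-3-{(4R,5Z,7E)-4-[(4R)-4-benzyl-2-oxo-1,3-oxazolidine-3-carbonyl]-5-[(triisopropylsilyl)oxy]nona-5,7-dien-1-yl}-3-methyloxiran-2-yl]methyl pivalate | CC(C)(C)C(=O)OC[C@@H]1O[C@]1(C)CCC[C@H](/C(O[Si](C(C)C)(C(C)C)C(C)C)=C/C=C/C)C(=O)N1[C@H](Cc2ccccc2)COC1=O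
F9 | step 10 | [(2S,3R)-3-[(4S,5Z,7E)-4-(hydroxymethyl)-5-[(triisopropylsilyl)oxy]nona-5,7-dien-1-yl]-3-methyloxiran-2-yl]methyl pivalate | CC(C)(C)C(=O)OC[C@@H]1O[C@]1(C)CCC[C@@H](CO)/C(O[Si](C(C)C)(C(C)C)C(C)C)=C/C=C/C
F0 | step 20 | none | none
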